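The ratio of the dissolution coefficient of solid substrate to the drain on dissolved substrate by reagent stands at 20.6 at the charge, and the reckoning for this flask starts there.

    crystals ⇌ target, rate k1*(cs1 - [target]) while solid is left; crystals form when [target] > cs1 (cs1 = 0.67 mM, k1 = 0.21 s⁻¹)
    reagent + target ⇌ idle adduct, settled at all times (K2 = 29 L mol⁻¹)
    solid substrate ⇌ dissolved substrate, rate k3*(cs3 - [dissolved substrate]) while solid is left; crystals form when [dissolved substrate] > cs3 (cs3 = 3.4 mM, k3 = 0.90 s⁻¹)
    2 reagent → self-condensation product (k4 = 1.7 L mol⁻¹ s⁻¹)
    dissolved substrate + reagent → target (k5 = 2.3 L mol⁻¹ s⁻¹)
    dissolved substrate + target → side product (k6 = 2.8 L mol⁻¹ s⁻¹)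

solid substrate 20 mM; reagent 19.0 mM; time 15 s

- amber: doubling the amount of reagent, all else as stated
- red: doubling the solubility in step 3, all else as stated
- grey: doubling the solubility in step 1, all else as stated
- violet: doubling the dissolution coefficient of step 1, all else as stated

- target and idle adduct and crystals together at 15 s, in percent of the solid substrate charged
- the change that raises the amount of target and idle adduct and crystals together at 15 s, in percent of the solid substrate charged most ("none" if none brings more than 2 percentage points) (amber / red / grey / violet / none)
- amount of target and idle adduct and crystals together at 15 s, in percent of the solid substrate charged, after red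

- percentages count the solid substrate that a species holds: one side product counts as two
- target is meant together with its idle adduct and crystals
- for a step with 2 of a species take k times the square, and two of it per event
- solid, in amounts per volume of the solution: solid substrate, crystals
- at the start none of the solid substrate is in solution
- run time (flask): 15 s

With that ratio, c(dissolved substrate) climbs from zero to close to its solubility 3.4 mM and stays there while solid is left. Formation of target is therefore pseudo-first-order in reagent, with constant 0.00782 s⁻¹. Two reckonings of my own follow from it.

Reagent held at its charge for the whole run:

y ≈ 0.00782 s⁻¹ × 19.0 mM × 15 s / 20 mM = 11.1%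

Reagent falling: at charged reagent and c(dissolved substrate) at its solubility, self-condensation takes reagent 8.26 times faster than formation of target, with a first half-life by this step alone of h = 15.5 s. The effective time is the time at full charged reagent that delivers the same target as the falling reagent does:

t_eff = h × ln(1 + 15 s/h) = 10.5 s

y ≈ 0.00782 s⁻¹ × 19.0 mM × 10.5 s / 20 mM = 7.79%

The two part by a factor 0.700. The first cheats, because h is about as long as the run. The second counts the first 1.11 s, while dissolved substrate rises, at full rate, so it leans high.

Doubling the solubility of solid substrate (red) multiplies the second line by 2, to 15.6%. Doubling reagent (amber) multiplies it by 1.59. Grey and violet enter neither line, so this reckoning picks red.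

The forecast gives 6.1%, red and 11.4%, both yields below mine. Its grounds open with “Dissolved substrate sits near its solubility after about a second”.

The simulation gives 6.16%, red with 5.2 percentage points against 3.4 points for amber, and 11.4%, so the forecast stands and my reckoning read high. At 7.50 s dissolved substrate in the flask stood at 96.6% of saturation. Read back from y, the effective time is 8.29 s, shorter than the 10.5 s reckoned. For y to stand 5 points from the value of this flask, and so off the forecast's figure, the nearest settings are a solid substrate charge down at 11.0 mM or a time out at 41.1 s.

The neighbour flask charged with 5.0 mM of solid substrate has the same reagent charge, so its effective time is taken as unchanged: 10.5 s gives 31.2%, and the read 8.29 s gives 24.6%. Computed, that neighbour flask reaches 24.6%, with 6.43% of its solid substrate left.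

The numbers of this flask come from no measurement, and the outcome is calculated.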